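**Plan**
- Retrosynthetic cuts: the C6–OMe bond and the C3 ketone are traced back to an alkenylsilane and a protected carbinol. The ring is then cut at C6–C7 (as the alkyne C6≡C7), then at the lactone C1–O bond. The alcohol half is cut at C10–C11, the acid half at C2–C3 and C5–C6.
- Forward order: acid 11 (C1–C6) and alcohol 26 (C7–C13) are built separately and esterified. The only ring, the 14-membered lactone, is closed by alkyne metathesis. The triple bond is then turned into the methyl enol ether, and C3 is oxidised near the end.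
- Enabling feature: with the ring counted from the lactone carbonyl (C1) to the ethyl-bearing carbinol (C13), the enol ether C6(OMe)=C7H has C5 and C8 on the same side. That is the outcome of a syn addition across a ring alkyne C6≡C7. The tertiary C4 hydroxyl is homopropargylic to that alkyne and can hand a silicon atom to C6.
- Stereochemistry: C4 from a Sharpless epoxidation, C2 (and the transient C3 carbinol) from an Evans aldol, C8 from an Evans alkylation, C13 from a CBS reduction. The 11Z alkene comes from an anti carbomagnesiation, and the C6=C7 geometry from the tethered syn-hydrosilylation.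

Key step: step 20

Numbering used in names: C1 = lactone carbonyl, then C2 to C13 (ethyl-bearing carbinol carbon), then the ring oxygen. Every macrocycle below carries 2-methyl, 8-methyl, 10-methylidene, 12-methyl, 13-ethyl and the 11Z alkene.
Remark on the chemistry: the C3 carbinol from step 6 is drawn as the (3R) epimer expected from the Evans syn transition state; its configuration is erased by the oxidation in step 27.

Step 1
Reactants: 1 2-methylenepropane-1,3-diol
Product: 2 2-{[tert-butyl(diphenyl)silyl]oxymethyl}prop-2-en-1-ol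
Conditions: NaH (1.0 equiv), THF, 0 °C to rt; then TBDPSCl (1.0 equiv)
Reagents that add atoms: tert-butyl(chloro)diphenylsilane, CC(C)(C)[Si](Cl)(c1ccccc1)c1ccccc1
Why: O-silylation of a symmetrical diol through its sparingly soluble monosodium alkoxide (Williamson-type silyl ether formation) should stop after one hydroxyl has reacted.

Step 2
Reactants: 2 mono-TBDPS allylic alcohol
Product: 3 [(2R)-2-{[tert-butyl(diphenyl)silyl]oxymethyl}oxiran-2-yl]methanol
Conditions: Ti(OiPr)4 (cat.), D-(−)-diethyl tartrate (cat.), tBuOOH, 4 Å MS, CH2Cl2, −20 °C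
Reagents that add atoms: tert-butyl hydroperoxide, CC(C)(C)OO
Why: Sharpless asymmetric epoxidation of a 2-substituted allylic alcohol, in which the titanium tartrate complex made from D-(−)-diethyl tartrate should deliver oxygen to the face that gives the (R)-epoxide, whose quaternary carbon becomes C4.

Step 3
Reactants: 3 (R)-epoxy alcohol
Product: 4 (2S)-2-{[tert-butyl(diphenyl)silyl]oxymethyl}hex-4-yne-1,2-diol
Conditions: propyne (3.5 equiv), n-BuLi (3.3 equiv), THF, −78 °C; BF3·OEt2 (3 equiv); then 3, −78 °C; aq. NH4Cl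
Reagents that add atoms: propyne (used as propynyllithium), CC#C
Why: BF3-promoted SN2 opening of an epoxide by a lithium acetylide occurs at the unsubstituted CH2 terminus (one equivalent of acetylide is spent on the free hydroxyl), so the C5–C6 bond forms without touching the quaternary stereocentre, whose descriptor changes from R to S only through the priority rules.

Step 4
Reactants: 4 (S)-alkyne diol
Product: 5 (2S)-1-[tert-butyl(diphenyl)silyl]oxy-2-(trimethylsilyloxy)-2-[(trimethylsilyloxy)methyl]hex-4-yne
Conditions: TMSOTf, 2,6-lutidine, CH2Cl2, −78 to 0 °C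
Reagents that add atoms: trimethylsilyl triflate, C[Si](C)(C)OS(=O)(=O)C(F)(F)F
Why: Silyl triflate silylation caps the primary and the hindered tertiary hydroxyl without generating an alkoxide, so the TBDPS group should not migrate between the two primary oxygens, which would erode the stereocentre.

Step 5
Reactants: 5 bis-trimethylsilyl ether
Product: 6 (2R)-2-{[tert-butyl(diphenyl)silyl]oxymethyl}-2-(trimethylsilyloxy)hex-4-ynal
Conditions: (COCl)2, DMSO, CH2Cl2, −78 to −40 °C; Et3N, −78 to 0 °C
Reagents that add atoms: none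
Why: Under Swern conditions an unhindered primary trimethylsilyl ether is cleaved and oxidised directly to the aldehyde while the tertiary trimethylsilyl ether stays, which avoids a free α-hydroxy aldehyde and gives an aldehyde with no α-hydrogen to epimerise.

Step 6
Reactants: 6 α-silyloxy aldehyde; 7 (4R)-4-benzyl-3-propanoyl-1,3-oxazolidin-2-one
Product: 9 (4R)-4-benzyl-3-[(2R,3R,4R)-4-{[tert-butyl(diphenyl)silyl]oxymethyl}-3-hydroxy-2-methyl-4-(trimethylsilyloxy)oct-6-ynoyl]-1,3-oxazolidin-2-one, via dibutylboron Z-enolate 8 (not isolated)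
Conditions: 7 (1.2 equiv), Bu2BOTf, Et3N, CH2Cl2, 0 °C; then 6, −78 to 0 °C; pH 7 buffer, MeOH, H2O2
Reagents that add atoms: none
Why: Evans syn aldol in which the Z-boron enolate reacts through a closed Zimmerman–Traxler chair and the benzyl group of the auxiliary shields one enolate face, which should set C2 as R and C3 as R under reagent control, a C3 epimer being harmless because C3 is oxidised in step 27.

Step 7
Reactants: 9 aldol adduct
Product: 10 (4R)-4-benzyl-3-[(2R,3R,4R)-4-{[tert-butyl(diphenyl)silyl]oxymethyl}-2-methyl-3-(triethylsilyloxy)-4-(trimethylsilyloxy)oct-6-ynoyl]-1,3-oxazolidin-2-one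
Conditions: TESOTf, 2,6-lutidine, CH2Cl2, −78 to 0 °C
Reagents that add atoms: triethylsilyl triflate, CC[Si](CC)(CC)OS(=O)(=O)C(F)(F)F
Why: Silyl triflate silylation is strong enough for the secondary hydroxyl next to the quaternary centre and blocks retro-aldol cleavage in the next step.

Step 8
Reactants: 10 silylated imide
Product: 11 (2R,3R,4R)-4-{[tert-butyl(diphenyl)silyl]oxymethyl}-2-methyl-3-(triethylsilyloxy)-4-(trimethylsilyloxy)oct-6-ynoic acid
Conditions: LiOH, H2O2, THF/H2O, 0 °C; Na2SO3; dilute HCl to pH 4
Reagents that add atoms: hydrogen peroxide, OO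
Why: Auxiliary hydrolysis with lithium hydroperoxide, which attacks the exocyclic imide carbonyl even in hindered acyl oxazolidinones and does not enolise C2 at 0 °C.

Step 9
Reactants: 7 (4R)-4-benzyl-3-propanoyl-1,3-oxazolidin-2-one; 12 2,3-dibromopropene
Product: 14 (4R)-4-benzyl-3-[(2S)-4-bromo-2-methylpent-4-enoyl]-1,3-oxazolidin-2-one, via sodium Z-enolate 13 (not isolated)
Conditions: NaN(SiMe3)2, THF, −78 °C; then 12 (3 equiv), −78 to −40 °C
Reagents that add atoms: none
Why: Evans asymmetric alkylation in which the chelated Z-sodium enolate is alkylated by the allylic bromide end of 12 (SN2) on the face opposite the benzyl group, which should give the (2S) centre that becomes C8 while the vinylic bromide stays inert.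

Step 10
Reactants: 14 alkylated imide
Product: 15 (2S)-4-bromo-2-methylpent-4-en-1-ol
Conditions: LiBH4, MeOH (1 equiv), Et2O, 0 °C
Reagents that add atoms: none
Why: Reductive cleavage of the acyl oxazolidinone with lithium borohydride gives the primary alcohol without touching the stereocentre or the vinyl bromide.

Step 11
Reactants: 15 bromo alcohol
Product: 16 (2S)-4-bromo-2-methylpent-4-enal
Conditions: Dess–Martin periodinane, NaHCO3, CH2Cl2, 0 °C to rt
Reagents that add atoms: none
Why: Dess–Martin oxidation under buffered, non-basic conditions should give the α-branched aldehyde without epimerisation, and the volatile product is used at once in solution.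

Step 12
Reactants: 16 bromo aldehyde
Product: 17 (4S)-2-bromo-4-methylhex-1-en-5-yne
Conditions: dimethyl (1-diazo-2-oxopropyl)phosphonate, K2CO3, MeOH, 0 °C to rt
Reagents that add atoms: dimethyl (1-diazo-2-oxopropyl)phosphonate, COP(=O)(OC)C(=[N+]=[N-])C(C)=O
Why: Ohira–Bestmann (Seyferth–Gilbert) homologation turns the aldehyde into the terminal alkyne under mild carbonate conditions that normally leave an α-methyl stereocentre intact.

Step 13
Reactants: 17 terminal alkyne
Product: 19 (4S)-2-bromo-4-methylhept-1-en-5-yne, via lithium acetylide 18 (not isolated)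
Conditions: LiN(iPr)2, THF, −78 °C; MeI, −78 °C to rt
Reagents that add atoms: iodomethane, CI
Why: Deprotonation of the terminal alkyne and SN2 methylation of the acetylide install the methyl cap needed for alkyne metathesis, an amide base being chosen so that the vinyl bromide does not undergo halogen–lithium exchange.

Step 14
Reactants: 20 pent-1-yn-3-ol (racemic)
Product: 22 (1Z)-1-iodo-2-methylpent-1-en-3-ol (racemic), via alkenylmagnesium alkoxide chelate 21 (not isolated)
Conditions: MeMgBr (3 equiv), CuI (cat.), THF, −10 °C to rt; then I2, −78 to 0 °C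
Reagents that add atoms: methylmagnesium bromide, C[Mg]Br; iodine, II
Why: Copper-catalysed anti-carbomagnesiation of the propargylic magnesium alkoxide puts methyl on the alkyne carbon next to the carbinol and magnesium on the terminal carbon inside a five-membered chelate, so iodinolysis with retention should give only the Z iodide that later becomes the 11Z alkene.

Step 15
Reactants: 22 racemic Z-iodo alcohol
Product: 23 (1Z)-1-iodo-2-methylpent-1-en-3-one
Conditions: Dess–Martin periodinane, NaHCO3, CH2Cl2, 0 °C to rt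
Reagents that add atoms: none
Why: Dess–Martin oxidation removes the racemic carbinol centre under iodide-free, non-nucleophilic conditions, so the Z β-iodo enone should not isomerise by addition–elimination.

Step 16
Reactants: 23 Z-iodo enone
Product: 24 (3S,1Z)-1-iodo-2-methylpent-1-en-3-ol
Conditions: (R)-2-methyl-CBS-oxazaborolidine (cat.), BH3·SMe2, THF, −30 °C
Reagents that add atoms: none
Why: Corey–Bakshi–Shibata reduction in which the α-branched alkenyl group acts as the large and ethyl as the small substituent, so the (R)-catalyst should deliver hydride to the face that gives the (S)-carbinol, the future C13.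

Step 17
Reactants: 24 (S)-Z-iodo alcohol
Product: 25 (3S,1Z)-2-methyl-1-(trimethylstannyl)pent-1-en-3-ol
Conditions: Me3SnSnMe3 (1.5 equiv), Pd(PPh3)4 (cat.), toluene, 80 °C
Reagents that add atoms: hexamethylditin, C[Sn](C)(C)[Sn](C)(C)C
Why: Palladium-catalysed stannylation of an alkenyl iodide with a distannane (oxidative addition to zerovalent palladium, transmetalation, reductive elimination) keeps the Z geometry and tolerates the free hydroxyl.

Step 18
Reactants: 19 bromo enyne; 25 Z-stannyl alcohol
Product: 26 (3S,4Z,8S)-4,8-dimethyl-6-methylideneundec-4-en-9-yn-3-ol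
Conditions: Pd(PPh3)4 (cat.), CuTC (Cu(O2CC4H3S), copper thiophene-2-carboxylate), [NBu4][Ph2PO2], DMF, rt
Reagents that add atoms: none
Why: Stille–Migita coupling of a 2-bromo-1-alkene with a Z-alkenylstannane, promoted at room temperature by the copper carboxylate and the tin-scavenging phosphinate, forms C10–C11 with retention of the alkene geometry and leaves the internal alkyne alone.

Step 19
Reactants: 11 C1–C6 acid; 26 C7–C13 alcohol
Product: 28 seco diyne ester (3S,4Z,8S)-4,8-dimethyl-6-methylideneundec-4-en-9-yn-3-yl (2R,3R,4R)-4-{[tert-butyl(diphenyl)silyl]oxymethyl}-2-methyl-3-(triethylsilyloxy)-4-(trimethylsilyloxy)oct-6-ynoate, via mixed anhydride 27 (not isolated)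
Conditions: 2,4,6-Cl3C6H2COCl, Et3N, toluene, rt; then 26, DMAP, rt
Reagents that add atoms: none
Why: Yamaguchi esterification, in which DMAP attacks the less hindered acyl carbon of the mixed anhydride and transfers the acyl group to the secondary allylic alcohol without breaking its C13–O bond, so C13 keeps its configuration.

Step 20
Reactants: 28 seco diyne ester
Product: 29 cycloalkyne lactone (2R,3R,4R,8S,13S,11Z) with C6≡C7; 3-OSiEt3; 4-OSiMe3; 4-CH2OSiPh2tBu
Conditions: Mo(≡CC6H4OMe-4)(OSiPh3)3 (cat.), 5 Å MS, toluene (2 mM), rt to 60 °C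
Reagents that add atoms: none
Why: The molybdenum alkylidyne adds to one methyl-capped alkyne by [2+2] cycloaddition to a metallacyclobutadiene, cycloreverts to a substrate-bound alkylidyne, and repeats the sequence on the second alkyne within the same molecule, so that C6≡C7 forms and but-2-yne leaves. The closest known reaction type is ring-closing alkyne metathesis of methyl-capped diynes with molybdenum alkylidyne triarylsilanolate catalysts. The single ring, the 14-membered lactone, closes end to end through the C6–C7 bond, and a ring of this size holds a triple bond without strain. No stereocentre is created, and C2, C3, C4, C8, C13 and the 11Z alkene lie outside the reacting atoms. The step needs selectivity for alkynes over the three alkenes, which the alkylidyne provides because it does not engage olefins, and ring closure over oligomerisation, which high dilution and the sieves that absorb but-2-yne should secure.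

Step 21
Reactants: 29 cycloalkyne lactone
Product: 30 cycloalkyne lactone with free 4-OH; 3-OSiEt3; 4-CH2OSiPh2tBu
Conditions: PPTS (cat.), MeOH/CH2Cl2, 0 °C
Reagents that add atoms: none
Why: Acid-catalysed methanolysis (selective silyl ether solvolysis) should remove the small trimethylsilyl group while the bulkier triethylsilyl ether on the hindered C3 oxygen and the TBDPS ether survive.

Step 22
Reactants: 30 C4 alcohol
Product: 32 bicyclic alkenylsiloxane (2,2-dimethyl-1,2-oxasilolane spanning O–C4–C5–C6–Si; C6=C7 with C5 and C8 cis), via dimethylsilyl ether 31 (not isolated)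
Conditions: Me2SiHCl, Et3N, DMAP (cat.), CH2Cl2, 0 °C to rt; then Pt2(dvtms)3 (cat., dvtms = 1,3-divinyltetramethyldisiloxane), toluene, rt to 50 °C
Reagents that add atoms: chlorodimethylsilane, C[SiH](C)Cl
Why: O-silylation followed by platinum-catalysed intramolecular hydrosilylation, in which the Si–H unit tethered to the C4 oxygen adds syn across C6≡C7 in the 5-exo-dig mode, so silicon ends on C6, hydrogen on C7, and C5 and C8 are cis, the diene being unable to compete with the tethered alkyne.

Step 23
Reactants: 32 bicyclic alkenylsiloxane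
Product: 33 alkenyl iodide (6-iodo; C6=C7 with C5 and C8 cis; free 4-OH; 3-OSiEt3; 4-CH2OSiPh2tBu)
Conditions: N-iodosuccinimide, 2,6-lutidine, (CF3)2CHOH/CH2Cl2, 0 °C; aq. NaHCO3/Na2S2O3
Reagents that add atoms: N-iodosuccinimide, O=C1CCC(=O)N1I
Why: Iododesilylation, in which electrophilic iodine attacks the silicon-bearing C6 and the β-silyl cation loses silicon faster than it rotates, so iodine should replace silicon with retention while hydrolysis of the remaining Si–O bond frees the C4 hydroxyl.

Step 24
Reactants: 33 alkenyl iodide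
Product: 34 alkenyl pinacol boronate (6-Bpin; C5 and C8 cis)
Conditions: B2pin2, PdCl2(PPh3)2 (cat.), PPh3, KOPh, toluene, 50 °C
Reagents that add atoms: bis(pinacolato)diboron, CC1(C)OB(OC1(C)C)B1OC(C)(C)C(C)(C)O1
Why: Miyaura borylation of an alkenyl iodide with phenoxide as a mild base proceeds with retention of geometry and is too weakly basic to ionise the C4 hydroxyl towards the lactone.

Step 25
Reactants: 34 alkenyl boronate
Product: 35 methyl enol ether (6-OMe; C5 and C8 cis; free 4-OH; 3-OSiEt3; 4-CH2OSiPh2tBu)
Conditions: Cu(OAc)2 (2.5 equiv), Et3N, MeOH, air, rt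
Reagents that add atoms: methanol, CO
Why: Chan–Lam–Evans-type oxidative C–O coupling, in which the alkenyl group passes from boron to divalent copper and reductive elimination from a trivalent copper methoxide forms C6–OMe with retention of geometry under non-acidic conditions that the enol ether tolerates.

Step 26
Reactants: 35 methyl enol ether
Product: 36 C3,C4-diol (4-CH2OSiPh2tBu retained)
Conditions: HF·pyridine, pyridine, THF, 0 °C to rt
Reagents that add atoms: none
Why: Buffered fluoride desilylation should cleave the secondary triethylsilyl ether much faster than the primary TBDPS ether, and the excess pyridine keeps the medium mild enough for the methyl enol ether.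

Step 27
Reactants: 36 diol
Product: 37 β-keto lactone (C3 ketone; free 4-OH; 4-CH2OSiPh2tBu)
Conditions: Dess–Martin periodinane, NaHCO3, CH2Cl2, 0 °C
Reagents that add atoms: none
Why: Dess–Martin oxidation converts only the secondary C3 alcohol (the tertiary C4 hydroxyl cannot be oxidised) under buffered conditions that expose neither the enol ether to acid nor the newly acidic C2–H to base.

Step 28
Reactants: 37 β-keto lactone
Product: 38 target (2R,4R,8S,13S,6E,11Z)-13-ethyl-4-hydroxy-4-(hydroxymethyl)-6-methoxy-2,8,12-trimethyl-10-methylidene 14-membered lactone with C3 ketone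
Conditions: Bu4NF, AcOH (1:1), THF, 0 °C to rt
Reagents that add atoms: none
Why: Fluoride desilylation buffered with acetic acid removes the TBDPS group near neutrality, so neither the enol ether (acid) nor the β-keto lactone and its C2 stereocentre (base) should suffer.

**Compound list**

1 | 2-methylenepropane-1,3-diol | C=C(CO)CO | starting material
2 | 2-{[tert-butyl(diphenyl)silyl]oxymethyl}prop-2-en-1-ol | C=C(CO)CO[Si](c1ccccc1)(c1ccccc1)C(C)(C)C | intermediate
3 | [(2R)-2-{[tert-butyl(diphenyl)silyl]oxymethyl}oxiran-2-yl]methanol | OC[C@]1(CO[Si](c2ccccc2)(c2ccccc2)C(C)(C)C)CO1 | intermediate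
4 | (2S)-2-{[tert-butyl(diphenyl)silyl]oxymethyl}hex-4-yne-1,2-diol | OC[C@](O)(CO[Si](c1ccccc1)(c1ccccc1)C(C)(C)C)CC#CC | intermediate
5 | (2S)-1-[tert-butyl(diphenyl)silyl]oxy-2-(trimethylsilyloxy)-2-[(trimethylsilyloxy)methyl]hex-4-yne | C[Si](C)(C)OC[C@](O[Si](C)(C)C)(CO[Si](c1ccccc1)(c1ccccc1)C(C)(C)C)CC#CC | intermediate
6 | (2R)-2-{[tert-butyl(diphenyl)silyl]oxymethyl}-2-(trimethylsilyloxy)hex-4-ynal | O=C[C@](O[Si](C)(C)C)(CO[Si](c1ccccc1)(c1ccccc1)C(C)(C)C)CC#CC | intermediate
7 | (4R)-4-benzyl-3-propanoyl-1,3-oxazolidin-2-one | CCC(=O)N1[C@H](Cc2ccccc2)COC1=O | starting material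
8 | dibutylboron Z-enolate of 7 | C/C=C(\OB(CCCC)CCCC)N1[C@H](Cc2ccccc2)COC1=O | intermediate
9 | (4R)-4-benzyl-3-[(2R,3R,4R)-4-{[tert-butyl(diphenyl)silyl]oxymethyl}-3-hydroxy-2-methyl-4-(trimethylsilyloxy)oct-6-ynoyl]-1,3-oxazolidin-2-one | O=C(N1[C@H](Cc2ccccc2)COC1=O)[C@H](C)[C@@H](O)[C@](O[Si](C)(C)C)(CO[Si](c1ccccc1)(c1ccccc1)C(C)(C)C)CC#CC | intermediate
10 | (4R)-4-benzyl-3-[(2R,3R,4R)-4-{[tert-butyl(diphenyl)silyl]oxymethyl}-2-methyl-3-(triethylsilyloxy)-4-(trimethylsilyloxy)oct-6-ynoyl]-1,3-oxazolidin-2-one | O=C(N1[C@H](Cc2ccccc2)COC1=O)[C@H](C)[C@@H](O[Si](CC)(CC)CC)[C@](O[Si](C)(C)C)(CO[Si](c1ccccc1)(c1ccccc1)C(C)(C)C)CC#CC | intermediate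
11 | (2R,3R,4R)-4-{[tert-butyl(diphenyl)silyl]oxymethyl}-2-methyl-3-(triethylsilyloxy)-4-(trimethylsilyloxy)oct-6-ynoic acid | OC(=O)[C@H](C)[C@@H](O[Si](CC)(CC)CC)[C@](O[Si](C)(C)C)(CO[Si](c1ccccc1)(c1ccccc1)C(C)(C)C)CC#CC | intermediate
12 | 2,3-dibromopropene | C=C(Br)CBr | starting material
13 | sodium Z-enolate of 7 | C/C=C(\O[Na])N1[C@H](Cc2ccccc2)COC1=O | intermediate
14 | (4R)-4-benzyl-3-[(2S)-4-bromo-2-methylpent-4-enoyl]-1,3-oxazolidin-2-one | C=C(Br)C[C@H](C)C(=O)N1[C@H](Cc2ccccc2)COC1=O | intermediate
15 | (2S)-4-bromo-2-methylpent-4-en-1-ol | C=C(Br)C[C@H](C)CO | intermediate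
16 | (2S)-4-bromo-2-methylpent-4-enal | C=C(Br)C[C@H](C)C=O | intermediate
17 | (4S)-2-bromo-4-methylhex-1-en-5-yne | C=C(Br)C[C@H](C)C#C | intermediate
18 | lithium acetylide of 17 | C=C(Br)C[C@H](C)C#C[Li] | intermediate
19 | (4S)-2-bromo-4-methylhept-1-en-5-yne | C=C(Br)C[C@H](C)C#CC | intermediate
20 | pent-1-yn-3-ol (racemic) | CCC(O)C#C | starting material
21 | alkenylmagnesium alkoxide chelate, 5-ethyl-4-methyl-2,5-dihydro-1,2-oxamagnesole (racemic) | CCC1O[Mg]C=C1C | intermediate
22 | (1Z)-1-iodo-2-methylpent-1-en-3-ol (racemic) | CCC(O)/C(C)=C\I | intermediate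
23 | (1Z)-1-iodo-2-methylpent-1-en-3-one | CCC(=O)/C(C)=C\I | intermediate
24 | (3S,1Z)-1-iodo-2-methylpent-1-en-3-ol | CC[C@H](O)/C(C)=C\I | intermediate
25 | (3S,1Z)-2-methyl-1-(trimethylstannyl)pent-1-en-3-ol | CC[C@H](O)/C(C)=C\[Sn](C)(C)C | intermediate
26 | (3S,4Z,8S)-4,8-dimethyl-6-methylideneundec-4-en-9-yn-3-ol | CC#C[C@@H](C)CC(=C)/C=C(/C)[C@H](CC)O | intermediate
27 | mixed anhydride of 11 with 2,4,6-trichlorobenzoic acid | O=C(OC(=O)[C@H](C)[C@@H](O[Si](CC)(CC)CC)[C@](O[Si](C)(C)C)(CO[Si](c1ccccc1)(c1ccccc1)C(C)(C)C)CC#CC)c1c(Cl)cc(Cl)cc1Cl | intermediate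
28 | seco diyne ester of 11 and 26 | CC#C[C@@H](C)CC(=C)/C=C(/C)[C@H](CC)OC(=O)[C@H](C)[C@@H](O[Si](CC)(CC)CC)[C@](O[Si](C)(C)C)(CO[Si](c1ccccc1)(c1ccccc1)C(C)(C)C)CC#CC | intermediate
29 | cycloalkyne lactone (2R,3R,4R,8S,13S,11Z), C6≡C7, 3-OSiEt3, 4-OSiMe3, 4-CH2OSiPh2tBu | C=C1/C=C(/C)[C@H](CC)OC(=O)[C@H](C)[C@@H](O[Si](CC)(CC)CC)[C@](O[Si](C)(C)C)(CO[Si](c2ccccc2)(c2ccccc2)C(C)(C)C)CC#C[C@@H](C)C1 | intermediate
30 | cycloalkyne lactone with free 4-OH | C=C1/C=C(/C)[C@H](CC)OC(=O)[C@H](C)[C@@H](O[Si](CC)(CC)CC)[C@](O)(CO[Si](c2ccccc2)(c2ccccc2)C(C)(C)C)CC#C[C@@H](C)C1 | intermediate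
31 | cycloalkyne lactone with 4-OSiHMe2 | C=C1/C=C(/C)[C@H](CC)OC(=O)[C@H](C)[C@@H](O[Si](CC)(CC)CC)[C@](O[SiH](C)C)(CO[Si](c2ccccc2)(c2ccccc2)C(C)(C)C)CC#C[C@@H](C)C1 | intermediate
32 | bicyclic alkenylsiloxane, oxasilolane O–C4–C5–C6–SiMe2, (6E) alkene with C5 and C8 cis | C=C1/C=C(/C)[C@H](CC)OC(=O)[C@H](C)[C@@H](O[Si](CC)(CC)CC)[C@@]2(CO[Si](c3ccccc3)(c3ccccc3)C(C)(C)C)O[Si](C)(C)/C(C2)=C/[C@@H](C)C1 | intermediate
33 | (6E)-6-iodo alkene lactone, free 4-OH | C=C1/C=C(/C)[C@H](CC)OC(=O)[C@H](C)[C@@H](O[Si](CC)(CC)CC)[C@](O)(CO[Si](c2ccccc2)(c2ccccc2)C(C)(C)C)C/C(I)=C\[C@@H](C)C1 | intermediate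
34 | (6Z)-6-(4,4,5,5-tetramethyl-1,3,2-dioxaborolan-2-yl) alkene lactone, C5 and C8 cis | C=C1/C=C(/C)[C@H](CC)OC(=O)[C@H](C)[C@@H](O[Si](CC)(CC)CC)[C@](O)(CO[Si](c2ccccc2)(c2ccccc2)C(C)(C)C)C/C(B2OC(C)(C)C(C)(C)O2)=C\[C@@H](C)C1 | intermediate
35 | (6E)-6-methoxy enol ether lactone, 3-OSiEt3, 4-OH, 4-CH2OSiPh2tBu | C=C1/C=C(/C)[C@H](CC)OC(=O)[C@H](C)[C@@H](O[Si](CC)(CC)CC)[C@](O)(CO[Si](c2ccccc2)(c2ccccc2)C(C)(C)C)C/C(OC)=C\[C@@H](C)C1 | intermediate
36 | enol ether lactone with 3-OH and 4-OH, 4-CH2OSiPh2tBu | C=C1/C=C(/C)[C@H](CC)OC(=O)[C@H](C)[C@@H](O)[C@](O)(CO[Si](c2ccccc2)(c2ccccc2)C(C)(C)C)C/C(OC)=C\[C@@H](C)C1 | intermediate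
37 | β-keto lactone, 4-OH, 4-CH2OSiPh2tBu | C=C1/C=C(/C)[C@H](CC)OC(=O)[C@H](C)C(=O)[C@](O)(CO[Si](c2ccccc2)(c2ccccc2)C(C)(C)C)C/C(OC)=C\[C@@H](C)C1 | intermediate
38 | CNP0325854.3, (2R,4R,8S,13S,6E,11Z) | C=C1/C=C(/C)[C@H](CC)OC(=O)[C@H](C)C(=O)[C@](O)(CO)C/C(OC)=C\[C@@H](C)C1 | target

**Count and risks**

Total steps: 28. Longest linear sequence: 18 steps (steps 1–8, then 19–28, from 2-methylenepropane-1,3-diol).

Most likely to fail:

1. Step 23. Electrophilic iodine may attack the electron-rich 2-substituted diene (C10–C12) faster than the silicon-bearing C6, or the cationic intermediate may lose its geometry before silicon departs. Fallback: set out from 30 and return at 34, leaving silicon and iodine out altogether. Copper-catalysed syn-hydroboration (CuCl, NaOtBu, Xantphos, B2pin2, MeOH, THF, rt) should add boron to C6, the alkyne carbon flanked by the unbranched C5 methylene, and hydrogen to C7 on the same face. The methyl branch at C8 disfavours the other regiochemistry, so the selectivity rests on sterics instead of the tether. No compound outside the list is made on this path, which is entered below as none F0.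

2. Step 25. Transfer of the hindered, trisubstituted alkenyl group from the pinacol ester to divalent copper may be slow, so that protodeboronation or oxidation to the C6 ketone takes over. Fallback: set out from 34 and return at 35. KHF2 in MeOH/H2O should convert the pinacol ester into the potassium alkenyltrifluoroborate F1. This salt is then coupled with methanol under catalytic Cu(OAc)2·H2O, DMAP, 4 Å MS and O2 in CH2Cl2, a catalytic aerobic etherification of organotrifluoroborates that also proceeds with retention of alkene geometry.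

3. Step 28. Cleavage of the neopentyl-type TBDPS ether is slow, and during it the enol ether may hydrolyse or the β-keto lactone may epimerise at C2 or transacylate to the liberated primary hydroxyl. Fallback: set out from 35 and return at 38, with the slow desilylation moved to a stage that has no β-keto ester. Bu4NF/AcOH in THF should remove both silyl groups to give the triol enol ether F2. TESCl and imidazole in CH2Cl2 at −40 °C should silylate only the primary hydroxyl, giving the primary triethylsilyl ether F3. Dess–Martin oxidation as in step 27 gives the keto lactone F4. Its primary triethylsilyl ether should fall off within minutes with HF·pyridine/pyridine in THF at 0 °C, giving 38.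

**Further compounds**

F0 | step 23 | none | none
F1 | step 25 | potassium (6Z)-alkenyltrifluoroborate corresponding to 34 | C=C1/C=C(/C)[C@H](CC)OC(=O)[C@H](C)[C@@H](O[Si](CC)(CC)CC)[C@](O)(CO[Si](c2ccccc2)(c2ccccc2)C(C)(C)C)C/C([B-](F)(F)F)=C\[C@@H](C)C1.[K+]
F2 | step 28 | triol enol ether lactone (3-OH, 4-OH, 4-CH2OH) | C=C1/C=C(/C)[C@H](CC)OC(=O)[C@H](C)[C@@H](O)[C@](O)(CO)C/C(OC)=C\[C@@H](C)C1
F3 | step 28 | primary triethylsilyl ether of F2 | C=C1/C=C(/C)[C@H](CC)OC(=O)[C@H](C)[C@@H](O)[C@](O)(CO[Si](CC)(CC)CC)C/C(OC)=C\[C@@H](C)C1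
F4 | step 28 | β-keto lactone with 4-CH2OSiEt3 | C=C1/C=C(/C)[C@H](CC)OC(=O)[C@H](C)C(=O)[C@](O)(CO[Si](CC)(CC)CC)C/C(OC)=C\[C@@H](C)C1
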